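**Retrosynthetic overview**
1. Last disconnection: the bond between the enone carbonyl carbon C7 (on the quaternary ring carbon C8) and the exocyclic vinyl CH (C6). The same step also closes the pyranone ring (bond C4'–C5'), so the target falls into lactol 23 and the acyclic iodo ester 27 (nickel-catalysed cyclisation/carbonyl-Heck cascade).
2. Enabling feature: C7 has the carbinol oxygen γ to it (O–C10–C9–C8–C7) and C8 is quaternary, so C7 can be stored as a non-enolisable, trans-fused five-membered lactol ring. In the 5-alkylidene-5,6-dihydro-2H-pyran-2-one the acyl carbon is cis to C4'–H across C5'=C6, the pattern left by syn addition across the alkyne of a 1,1-dimethylpropargyl ester.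
3. Glycidate and furyl ketone come from a temporary ring D lactone (C13–C14=C15–C16(=O)–O–C17): intramolecular Horner–Wadsworth–Emmons reaction at the hindered C14 ketone, nucleophilic epoxidation, methanolysis, oxidation at C17.
4. C13 is set by methylating an α-formyl ketone anti to the axial C8 methyl of the trans-fused bicycle. C9 and C8 come from cuprate addition and aldol reaction on (R)-5-methylbutenolide (C10 from (R)-but-3-yn-2-ol). Ring C is closed by ring-closing metathesis.
5. Ring order: butenolide (later the lactol ring) → ring C → ring D lactone → oxirane → ring D and the lactol ring opened → pyranone ring (key step); the furan is bought as 3-bromofuran.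

Key step: step 18

Numbering used in the text: ring C = C8, C9, C11, C12, C13, C14; C7 on C8; C10 on C9; C15/C16 = epoxide CH and ester carbon; C17 = furyl carbonyl carbon; C6 = enone CH; primed numbers = pyranone ring.
Remark (assumption): centres that are destroyed later (acetal carbon C7, carbinol carbons C14 and C17) should form as epimer mixtures; they are written without configuration and both epimers are carried on.

**Route**

Step 1
Reactants: 1 (R)-but-3-yn-2-ol
Product: 3 (R)-4-hydroxypent-2-ynoic acid, via dilithium alkoxide acetylide 2 (not isolated)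
Conditions: n-BuLi (2.1 equiv), THF, −78 → 0 °C; CO2, −78 °C; aq HCl
Reagents that add atoms: carbon dioxide O=C=O
Why: Double deprotonation gives the alkoxide acetylide, whose carbon is carboxylated by CO2 (acetylide carboxylation); the carbinol centre (later C10) is not touched.

Step 2
Reactants: 3 (R)-4-hydroxypent-2-ynoic acid
Product: 5 (R)-5-methylfuran-2(5H)-one, via (R,Z)-4-hydroxypent-2-enoic acid 4 (not isolated)
Conditions: H2 (1 atm), Pd/CaCO3 (Pb-poisoned), quinoline, EtOAc, rt; then TsOH (cat.), CH2Cl2
Reagents that add atoms: none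
Why: Lindlar-type semihydrogenation gives the (Z)-hydroxy acid, which lactonises to the butenolide with the carbinol centre unchanged.

Step 3
Reactants: 5 (R)-5-methylfuran-2(5H)-one
Product: 7 (3S,4S,5R)-3,5-dimethyl-4-(prop-2-en-1-yl)oxolan-2-one, via bromomagnesium enolate 6 (not isolated)
Conditions: CH2=CHCH2MgBr (2.2 equiv), CuBr·SMe2 (1.1 equiv), THF, −78 °C; then MeI, DMPU, −78 → −20 °C
Reagents that add atoms: allylmagnesium bromide C=CC[Mg]Br; iodomethane CI
Why: Tandem cuprate conjugate addition/enolate alkylation: the allyl group should add anti to the C5 methyl of the butenolide (sets C9) and MeI should enter anti to the new allyl group (this centre is re-enolised in step 4).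

Step 4
Reactants: 7 (3S,4S,5R)-3,5-dimethyl-4-(prop-2-en-1-yl)oxolan-2-one
Product: 9 (3R,4S,5R)-3-(1-hydroxyprop-2-en-1-yl)-3,5-dimethyl-4-(prop-2-en-1-yl)oxolan-2-one (carbinol epimers), via lithium enolate 8 (not isolated)
Conditions: LiN(i-Pr)2, THF, −78 °C; then acrolein, −78 °C; aq NH4Cl
Reagents that add atoms: acrolein C=CC=O
Why: Aldol 1,2-addition of the trisubstituted lactone enolate to acrolein from the face anti to the neighbouring allyl group should set the quaternary C8 with its methyl cis to the allyl group; the carbinol centre is removed in step 7.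

Step 5
Reactants: 9 (3R,4S,5R)-3-(1-hydroxyprop-2-en-1-yl)-3,5-dimethyl-4-(prop-2-en-1-yl)oxolan-2-one
Product: 10 (3R,3aS,7aR)-7-hydroxy-3,7a-dimethyl-3a,4,7,7a-tetrahydro-2-benzofuran-1(3H)-one (carbinol epimers)
Conditions: second-generation Grubbs catalyst (3 mol %), CH2Cl2 (0.01 M), 40 °C
Reagents that add atoms: none
Why: Ring-closing metathesis of the two terminal alkenes closes the cyclohexene (ring C) trans-fused to the lactone with loss of ethene; no stereocentre is touched.

Step 6
Reactants: 10 (3R,3aS,7aR)-7-hydroxy-3,7a-dimethyl-3a,4,7,7a-tetrahydro-2-benzofuran-1(3H)-one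
Product: 12 (3R,3aS,7aR)-1-methoxy-3,7a-dimethyl-1,3,3a,4,7,7a-hexahydro-2-benzofuran-7-ol (acetal and carbinol epimers), via lactol 11 (not isolated)
Conditions: i-Bu2AlH (2.2 equiv), CH2Cl2, −78 °C; then MeOH, PPTS, rt
Reagents that add atoms: methanol CO
Why: Lactone-to-lactol reduction at low temperature followed by Fischer-type acetalisation stores C7 at the aldehyde level and keeps the trans-fused five-membered ring as a conformational lock; the acetal centre is lost in step 16.

Step 7
Reactants: 12 (3R,3aS,7aR)-1-methoxy-3,7a-dimethyl-1,3,3a,4,7,7a-hexahydro-2-benzofuran-7-ol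
Product: 13 (3R,3aS,7aS)-1-methoxy-3,7a-dimethyl-3,3a,4,7a-tetrahydro-2-benzofuran-7(1H)-one (acetal epimers)
Conditions: MnO2, CH2Cl2, rt
Reagents that add atoms: none
Why: Allylic alcohol oxidation with MnO2 gives the cyclohexenone; the acetal and the three stereocentres are not affected.

Step 8
Reactants: 13 (3R,3aS,7aS)-1-methoxy-3,7a-dimethyl-3,3a,4,7a-tetrahydro-2-benzofuran-7(1H)-one
Product: 15 (3R,3aS,7aS)-6-(hydroxymethylidene)-1-methoxy-3,7a-dimethylhexahydro-2-benzofuran-7(1H)-one, via lithium enolate 14 (not isolated)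
Conditions: LiBH(s-Bu)3, THF, −78 °C; then HCO2CH2CF3, −78 → 0 °C; aq NH4Cl
Reagents that add atoms: 2,2,2-trifluoroethyl formate O=COCC(F)(F)F
Why: Conjugate hydride addition to the β-unsubstituted cyclohexenone gives the C13 enolate regiospecifically, and Claisen-type C-formylation gives the hydroxymethylene ketone; no stereocentre is set.

Step 9
Reactants: 15 (3R,3aS,7aS)-6-(hydroxymethylidene)-1-methoxy-3,7a-dimethylhexahydro-2-benzofuran-7(1H)-one
Product: 16 (3R,3aS,6S,7aS)-1-methoxy-3,6,7a-trimethyl-7-oxooctahydro-2-benzofuran-6-carbaldehyde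
Conditions: MeI, K2CO3, acetone, 40 °C
Reagents that add atoms: iodomethane CI
Why: C-Alkylation of the α-formyl ketone enolate: in the trans-fused bicycle the C8 methyl is axial and 1,3 to C13, so MeI should enter from the opposite face and set the quaternary C13 with its methyl trans to the C8 methyl.

Step 10
Reactants: 16 (3R,3aS,6S,7aS)-1-methoxy-3,6,7a-trimethyl-7-oxooctahydro-2-benzofuran-6-carbaldehyde
Product: 17 (3R,3aS,6S,7aS)-6-[furan-3-yl(hydroxy)methyl]-1-methoxy-3,6,7a-trimethylhexahydro-2-benzofuran-7(1H)-one (carbinol epimers)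
Conditions: 3-bromofuran, n-BuLi, THF, −78 °C; then 16, −78 °C; aq NH4Cl
Reagents that add atoms: 3-bromofuran Brc1ccoc1
Why: 1,2-Addition of 3-furyllithium (bromine–lithium exchange) to the neopentyl aldehyde, which is far more reactive than the ketone between two quaternary carbons; the C17 carbinol centre is oxidised later, so both epimers serve.

Step 11
Reactants: 17 (3R,3aS,6S,7aS)-6-[furan-3-yl(hydroxy)methyl]-1-methoxy-3,6,7a-trimethylhexahydro-2-benzofuran-7(1H)-one
Product: 18 furan-3-yl[(3R,3aS,6S,7aS)-1-methoxy-3,6,7a-trimethyl-7-oxooctahydro-2-benzofuran-6-yl]methyl (diethoxyphosphoryl)acetate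
Conditions: (EtO)2P(O)CH2CO2H, DCC, DMAP (cat.), CH2Cl2, 0 °C → rt
Reagents that add atoms: (diethoxyphosphoryl)acetic acid OC(=O)CP(=O)(OCC)OCC
Why: Steglich esterification of the secondary alcohol attaches the phosphonate through a tether that can reach the hindered C14 ketone.

Step 12
Reactants: 18 furan-3-yl[(3R,3aS,6S,7aS)-1-methoxy-3,6,7a-trimethyl-7-oxooctahydro-2-benzofuran-6-yl]methyl (diethoxyphosphoryl)acetate
Product: 19 tricyclic α,β-unsaturated δ-lactone (ring D: C13–C14=C15–C16(=O)–O–C17H(3-furyl); acetal ring intact; C8, C9, C10, C13 as in 17)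
Conditions: LiCl, DBU, MeCN, rt → 50 °C
Reagents that add atoms: none
Why: Intramolecular Horner–Wadsworth–Emmons olefination (Masamune–Roush conditions) closes the six-membered unsaturated lactone and forms C14=C15 at a ketone too hindered for the intermolecular reaction.

Step 13
Reactants: 19 tricyclic α,β-unsaturated δ-lactone
Product: 20 14,15-epoxy δ-lactone (epoxide oxygen cis to the C8 methyl and trans to the C13 methyl)
Conditions: t-BuOOH, n-BuLi, THF, −78 → 0 °C
Reagents that add atoms: tert-butyl hydroperoxide CC(C)(C)OO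
Why: Nucleophilic (Weitz–Scheffer-type) epoxidation with LiOO-t-Bu: conjugate attack at C14 should come from the face anti to the pseudoaxial C13 methyl, and because ring D holds C16 cis to C13 this fixes C14 and C15 together.

Step 14
Reactants: 20 14,15-epoxy δ-lactone
Product: 21 hydroxy ester (methyl glycidate with free C17 hydroxyl, C17 epimers; acetal intact)
Conditions: NaOMe (0.2 equiv), MeOH, 0 °C; AcOH quench
Reagents that add atoms: methanol CO
Why: Base-catalysed transesterification (methanolysis) opens the strained epoxy lactone to the methyl glycidate, which lets ring C relax to a chair; no stereocentre is touched.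

Step 15
Reactants: 21 hydroxy ester
Product: 22 keto ester (3-furyl ketone at C17; methyl glycidate; cyclic methyl acetal, acetal epimers)
Conditions: Dess–Martin periodinane, NaHCO3, CH2Cl2, rt
Reagents that add atoms: none
Why: Dess–Martin oxidation of the secondary furyl carbinol gives the ketone, removes the C17 centre and blocks relactonisation.

Step 16
Reactants: 22 keto ester
Product: 23 lactol (trans-fused cyclic hemiacetal of the C7 aldehyde with the C10 hydroxyl, hemiacetal epimers)
Conditions: AcOH/THF/H2O (3:1:1), 45 °C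
Reagents that add atoms: water O
Why: Mild acid hydrolysis of the cyclic methyl acetal gives the lactol, a masked γ-hydroxy aldehyde; the glycidic ester, which ionises poorly, should survive.

Step 17
Reactants: 24 (Z)-3-iodoprop-2-enoic acid; 25 2-methylbut-3-yn-2-ol
Product: 27 2-methylbut-3-yn-2-yl (Z)-3-iodoprop-2-enoate, via (Z)-3-iodoprop-2-enoyl chloride 26 (not isolated)
Conditions: (COCl)2, DMF (cat.), CH2Cl2, 0 °C; then 25, pyridine, DMAP (cat.), 0 °C → rt
Reagents that add atoms: none
Why: Acyl chloride formation and O-acylation of the tertiary propargylic alcohol (esterification) at low temperature should keep the (Z)-alkene geometry.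

Step 18
Reactants: 23 lactol; 27 2-methylbut-3-yn-2-yl (Z)-3-iodoprop-2-enoate
Product: 29 methyl (2S,3R,4R,5S,8R)-4-[(2E)-2-(2,2-dimethyl-6-oxo-2,6-dihydro-3H-pyran-3-ylidene)acetyl]-8-(furan-3-carbonyl)-5-[(1R)-1-hydroxyethyl]-4,8-dimethyl-1-oxaspiro[2.5]octane-2-carboxylate, via open-chain hydroxy aldehyde 28 (not isolated)
Conditions: Ni(cod)2 (20 mol %), PhP(CH2CH2PPh2)2 (24 mol %), 2,2,6,6-tetramethylpiperidine (2 equiv), MeCN/PhMe, 80 °C, slow addition of 27
Reagents that add atoms: none
Why: Proposed new method: zerovalent nickel adds oxidatively into the C–I bond of 27, 6-exo-dig syn-carbonickelation of the tethered alkyne closes the pyranone (bond C4'–C5') and places nickel on the exocyclic carbon C6 cis to C4'–H, aldehyde 28 (released from 23 by ring–chain tautomerism) inserts into the alkenyl–nickel bond to form C6–C7, and β-hydride elimination from the nickel alkoxide gives the ketone while the amine takes up HI and returns zerovalent nickel. The closest known reactions are the nickel-catalysed carbonyl-Heck coupling of aldehydes with aryl triflates or iodides (insertion, then β-hydride elimination) and the nickel- or palladium-catalysed carbometallative cyclisation of alkyne-tethered alkenyl halides; merging them on an alkenyl iodide and a lactol is new. The only ring closed is the six-membered lactone, by 6-exo-dig closure enforced by the ester tether, which also puts the acyl group on the terminal alkyne carbon. No stereocentre is formed: the (E)-geometry of C5'=C6 follows from syn insertion with retention at nickel, and C8 cannot epimerise because it is quaternary. The step needs ring closure before aldehyde capture and insertion before reduction; the first is secured by the low stationary concentration and neopentyl hindrance of the free aldehyde against an intramolecular insertion helped by the gem-dimethyl group, the second by a hindered amine that should not turn the lactol hydroxyl into a nickel alkoxide. Ketone, ester, epoxide and furan of 23 are not substrates for the alkenylnickel species, and the C10 hydroxyl is set free without protection.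

**Compound list**
1 | (R)-but-3-yn-2-ol | C[C@@H](O)C#C | starting material
2 | dilithium alkoxide acetylide of 1 | C[C@@H](O[Li])C#C[Li] | intermediate
3 | (R)-4-hydroxypent-2-ynoic acid | C[C@@H](O)C#CC(=O)O | intermediate
4 | (R,Z)-4-hydroxypent-2-enoic acid | C[C@@H](O)/C=C\C(=O)O | intermediate
5 | (R)-5-methylfuran-2(5H)-one | C[C@H]1OC(=O)C=C1 | intermediate
6 | bromomagnesium enolate of (4S,5R)-5-methyl-4-(prop-2-en-1-yl)oxolan-2-one | C[C@H]1OC(O[Mg]Br)=C[C@@H]1CC=C | intermediate
7 | (3S,4S,5R)-3,5-dimethyl-4-(prop-2-en-1-yl)oxolan-2-one | C[C@H]1OC(=O)[C@@H](C)[C@@H]1CC=C | intermediate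
8 | lithium enolate of 7 | C[C@H]1OC(O[Li])=C(C)[C@@H]1CC=C | intermediate
9 | (3R,4S,5R)-3-(1-hydroxyprop-2-en-1-yl)-3,5-dimethyl-4-(prop-2-en-1-yl)oxolan-2-one (carbinol epimers) | C[C@H]1OC(=O)[C@@](C)(C(O)C=C)[C@@H]1CC=C | intermediate
10 | (3R,3aS,7aR)-7-hydroxy-3,7a-dimethyl-3a,4,7,7a-tetrahydro-2-benzofuran-1(3H)-one (carbinol epimers) | C[C@H]1OC(=O)[C@@]2(C)C(O)C=CC[C@H]12 | intermediate
11 | (3R,3aS,7aR)-3,7a-dimethyl-1,3,3a,4,7,7a-hexahydro-2-benzofuran-1,7-diol (lactol, epimers) | C[C@H]1OC(O)[C@@]2(C)C(O)C=CC[C@H]12 | intermediate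
12 | (3R,3aS,7aR)-1-methoxy-3,7a-dimethyl-1,3,3a,4,7,7a-hexahydro-2-benzofuran-7-ol (acetal and carbinol epimers) | C[C@H]1OC(OC)[C@@]2(C)C(O)C=CC[C@H]12 | intermediate
13 | (3R,3aS,7aS)-1-methoxy-3,7a-dimethyl-3,3a,4,7a-tetrahydro-2-benzofuran-7(1H)-one (acetal epimers) | C[C@H]1OC(OC)[C@@]2(C)C(=O)C=CC[C@H]12 | intermediate
14 | lithium enolate from 1,4-reduction of 13 | C[C@H]1OC(OC)[C@@]2(C)C(O[Li])=CCC[C@H]12 | intermediate
15 | (3R,3aS,7aS)-6-(hydroxymethylidene)-1-methoxy-3,7a-dimethylhexahydro-2-benzofuran-7(1H)-one | C[C@H]1OC(OC)[C@@]2(C)C(=O)C(=CO)CC[C@H]12 | intermediate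
16 | (3R,3aS,6S,7aS)-1-methoxy-3,6,7a-trimethyl-7-oxooctahydro-2-benzofuran-6-carbaldehyde | C[C@H]1OC(OC)[C@@]2(C)C(=O)[C@](C)(C=O)CC[C@H]12 | intermediate
17 | (3R,3aS,6S,7aS)-6-[furan-3-yl(hydroxy)methyl]-1-methoxy-3,6,7a-trimethylhexahydro-2-benzofuran-7(1H)-one (carbinol epimers) | C[C@H]1OC(OC)[C@@]2(C)C(=O)[C@](C)(C(O)c3ccoc3)CC[C@H]12 | intermediate
18 | furan-3-yl[(3R,3aS,6S,7aS)-1-methoxy-3,6,7a-trimethyl-7-oxooctahydro-2-benzofuran-6-yl]methyl (diethoxyphosphoryl)acetate | C[C@H]1OC(OC)[C@@]2(C)C(=O)[C@](C)(C(OC(=O)CP(=O)(OCC)OCC)c3ccoc3)CC[C@H]12 | intermediate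
19 | tricyclic α,β-unsaturated δ-lactone (ring D with C14=C15 and 3-furyl at C17; acetal ring intact) | C[C@H]1OC(OC)[C@@]2(C)C3=CC(=O)OC(c4ccoc4)[C@]3(C)CC[C@H]12 | intermediate
20 | 14,15-epoxy δ-lactone (oxygen cis to the C8 methyl) | C[C@H]1OC(OC)[C@@]2(C)[C@@]34O[C@@H]3C(=O)OC(c5ccoc5)[C@]4(C)CC[C@H]12 | intermediate
21 | hydroxy ester: methyl glycidate with C17 carbinol and cyclic methyl acetal (C17 and acetal epimers) | COC(=O)[C@H]1O[C@@]12[C@](C)(C(O)c1ccoc1)CC[C@@H]1[C@@H](C)OC(OC)[C@@]21C | intermediate
22 | keto ester: methyl glycidate with 3-furyl ketone and cyclic methyl acetal (acetal epimers) | COC(=O)[C@H]1O[C@@]12[C@](C)(C(=O)c1ccoc1)CC[C@@H]1[C@@H](C)OC(OC)[C@@]21C | intermediate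
23 | lactol: trans-fused cyclic hemiacetal of the C7 aldehyde with the C10 hydroxyl (hemiacetal epimers) | COC(=O)[C@H]1O[C@@]12[C@](C)(C(=O)c1ccoc1)CC[C@@H]1[C@@H](C)OC(O)[C@@]21C | intermediate
24 | (Z)-3-iodoprop-2-enoic acid | OC(=O)/C=C\I | starting material
25 | 2-methylbut-3-yn-2-ol | CC(C)(O)C#C | starting material
26 | (Z)-3-iodoprop-2-enoyl chloride | ClC(=O)/C=C\I | intermediate
27 | 2-methylbut-3-yn-2-yl (Z)-3-iodoprop-2-enoate | C#CC(C)(C)OC(=O)/C=C\I | intermediate
28 | methyl (2S,3S,4R,5S,8R)-4-formyl-8-(furan-3-carbonyl)-5-[(1R)-1-hydroxyethyl]-4,8-dimethyl-1-oxaspiro[2.5]octane-2-carboxylate (open form of 23) | COC(=O)[C@H]1O[C@@]12[C@](C)(C(=O)c1ccoc1)CC[C@H]([C@@H](C)O)[C@@]2(C)C=O | intermediate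
29 | methyl (2S,3R,4R,5S,8R)-4-[(2E)-2-(2,2-dimethyl-6-oxo-2,6-dihydro-3H-pyran-3-ylidene)acetyl]-8-(furan-3-carbonyl)-5-[(1R)-1-hydroxyethyl]-4,8-dimethyl-1-oxaspiro[2.5]octane-2-carboxylate | COC(=O)[C@H]1O[C@@]12[C@](C)(C(=O)c1ccoc1)CC[C@H]([C@@H](C)O)[C@@]2(C)C(=O)/C=C1\C=CC(=O)OC1(C)C | target

**Step count and risks**
Total steps: 18. Longest linear sequence: 17 (steps 1–16, then step 18).

Most likely to fail:

1. Step 18. The alkenylnickel intermediate may be reduced when the lactol acts as a hydride donor (β-hydride elimination from a nickel lactolate), the terminal alkyne may oligomerise on nickel, or the aldehyde may be captured before ring closure. Fallback with known reactions, setting out from 25 and 23 and returning at 29: palladium-catalysed silylstannation of 25 (Me3SiSnBu3, Pd(PPh3)4, THF, 65 °C) should give (Z)-2-methyl-3-(tributylstannyl)-4-(trimethylsilyl)but-3-en-2-ol F1 by syn addition with tin on the internal carbon. Stille coupling with ethyl (Z)-3-iodoacrylate (Pd(PPh3)4, CuI, DMF), followed by lactonisation of the (Z)-hydroxy ester, gives (E)-6,6-dimethyl-5-[(trimethylsilyl)methylidene]-5,6-dihydro-2H-pyran-2-one F2. Iododesilylation with retention (NIS, (CF3)2CHOH, 0 °C) gives (E)-5-(iodomethylidene)-6,6-dimethyl-5,6-dihydro-2H-pyran-2-one F3. Nozaki–Hiyama–Kishi coupling of this iodide with lactol 23 (CrCl2, NiCl2 cat., DMSO) gives the C7-epimeric allylic alcohol F4, and MnO2, which oxidises only the allylic hydroxyl, returns to 29.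

2. Step 12. The phosphonate carbanion may fail to add to the C14 carbonyl, which lies between two quaternary carbons and can only be reached when ring C leaves its chair. Fallback from 17, returning at 19: acylation with bromoacetyl bromide and pyridine gives the bromoacetate F5; SmI2 (THF, −78 °C) effects an intramolecular Reformatsky addition to the β-hydroxy δ-lactone F6; dehydration (SOCl2, pyridine, 0 °C), possible only towards C15 because C8 and C13 carry no hydrogen, gives 19.

3. Step 13. Conjugate attack of the peroxide at the doubly neopentyl C14 may be slower than attack at the lactone carbonyl, or facial selectivity may be poor. Fallback from 17, returning at 20 and bypassing 18 and 19: chloroacetyl chloride and pyridine give the chloroacetate F7; an intramolecular Darzens condensation (KOt-Bu, THF, −78 → 0 °C), in which the reversible aldol addition should funnel to the trans-fused chloro alkoxide that can close anti to chloride, gives 20.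

Further compounds
F1 | step 18 | (Z)-2-methyl-3-(tributylstannyl)-4-(trimethylsilyl)but-3-en-2-ol | CC(C)(O)C(/[Sn](CCCC)(CCCC)CCCC)=C/[Si](C)(C)C
F2 | step 18 | (E)-6,6-dimethyl-5-[(trimethylsilyl)methylidene]-5,6-dihydro-2H-pyran-2-one | C[Si](C)(C)/C=C1\C=CC(=O)OC1(C)C
F3 | step 18 | (E)-5-(iodomethylidene)-6,6-dimethyl-5,6-dihydro-2H-pyran-2-one | I/C=C1\C=CC(=O)OC1(C)C
F4 | step 18 | C7-epimeric allylic alcohol (29 with CH(OH) in place of the C7 carbonyl) | COC(=O)[C@H]1O[C@@]12[C@](C)(C(=O)c1ccoc1)CC[C@H]([C@@H](C)O)[C@@]2(C)C(O)/C=C1\C=CC(=O)OC1(C)C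
F5 | step 12 | bromoacetate of 17 | C[C@H]1OC(OC)[C@@]2(C)C(=O)[C@](C)(C(OC(=O)CBr)c3ccoc3)CC[C@H]12
F6 | step 12 | β-hydroxy δ-lactone (C14 carbinol, ring D saturated) | C[C@H]1OC(OC)[C@@]2(C)C3(O)CC(=O)OC(c4ccoc4)[C@]3(C)CC[C@H]12
F7 | step 13 | chloroacetate of 17 | C[C@H]1OC(OC)[C@@]2(C)C(=O)[C@](C)(C(OC(=O)CCl)c3ccoc3)CC[C@H]12
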